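# Proposed synthesis of CNP0210711.2 (compound 26) by an amine-catalysed Michael–Michael–aldol cascade from (R)-linalool

**Numbering key**

1 (R)-linalool · 2 its triethylsilyl ether · 3 C8 aldehyde (not isolated) · 4 C8 alcohol · 5 C8 bromide · 6 3-methylbut-2-enal · 7 Grignard reagent (not isolated) · 8 trimethylsilyl enol ether (not isolated) · 9 C5 aldehyde · 10 nitroalkene aldehyde (precursor of the key step) · 11 propargyl alcohol · 12 silyl allylic alcohol · 13 silylacrolein · 14 ring B nitro aldehyde (not isolated) · 15 ring B dialdehyde (not isolated) · 16 bicyclic enal (product of the key step) · 17 nitro allylic alcohol · 18 allylic alcohol · 19 allylic mesylate (not isolated) · 20 C6-methyl allylsilane · 21 C1 alcohol · 22 isovanillic acid · 23 bis-silylated acid (not isolated) · 24 O-silyl isovanillic acid · 25 protected ester · 26 target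

**Remarks (assumptions)**

- The atom labels C1–C11 defined in the first section are used as locants for all bicyclic compounds and for the chain atoms that become them.
- C2 of 15, 16 and 17 is drawn as the epimer with the nitro group trans to silicon. This centre equilibrates through the nitronate and is deleted in step 10, so either epimer serves.
- The R enantiomer of the catalyst is assigned by analogy with the intermolecular three-component cascade. The assignment holds only if the tethered Michael step follows the same topicity.

## Analysis of the target

Compound 26 is the 3-hydroxy-4-methoxybenzoate (isovanillate) of a himachalane-type diol, a trans-fused bicycle in which cyclohexene ring A shares one bond with cycloheptane ring B. The atoms are labelled as follows: C1 carries the ester oxygen, C2 is a methylene, C3 and C4 are the ring-fusion methines (C3 bonded to C11, C4 to C7), C5=C6 is the ring A alkene with a methyl on C6, C7 bears two methyls, C8–C10 are methylenes and C11 is the tertiary carbinol carbon with its own methyl; ring A is C1–C6 and ring B is C3, C4, C7–C11. There are four stereocentres, (1R,3R,4R,11R) with these locants: H-3 and H-4 are trans, the C1 oxygen lies on the face of H-3, and on ring B the C11 hydroxyl is cis to H-3. Sensitive features are the secondary allylic ester (ionisation, allylic transposition), the tertiary alcohol (acid-induced elimination), the free phenol and the trisubstituted alkene, which must not migrate. The main difficulty is the C3–C4 bond: each of its carbons sits next to a fully substituted carbon (C11 and C7) and the bond is part of a seven-membered ring, so it is hard to form and its two stereocentres must be related to the carbinol centre. The feature used here is that ring A is a head-to-tail union of three two-carbon units: C5/C4 (carbonyl carbon and α-carbon of an aldehyde), C3/C2 (β- and α-carbon of a nitroalkene) and C1/C6 (β- and α-carbon of an enal). The chain C7–C11 that joins the first two units ends at C11 in a methyl(vinyl)carbinol that is (R)-linalool (1) itself.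

## Retrosynthetic reasoning

**Ester bond (26 ⇒ 25 ⇒ 21 + 24).** The acyl–oxygen bond at C1 is cut first because the allylic ester and the free phenol are the most fragile parts of 26. Acylating alcohol 21 with acid 24 leaves the C1–O bond intact, so the C1 configuration is not at risk. Both remaining hydroxyls are silyl ethers in 25, so one fluoride treatment finishes the synthesis.

**C1–O from C1–Si (21 ⇒ 20).** An oxygen substituent on the β-carbon of the enal partner would be expelled during iminium catalysis, so C1 is carried as a C–Si bond and oxidised with retention. C1 is allylic to C5=C6, so an arylsilane is the wrong mask here: electrophilic removal of the aryl group would first attack the allylsilane and cause protodesilylation with allylic shift. Silicon therefore carries a siloxy substituent from the outset (pentamethyldisiloxanyl), which lets the oxidation run under nucleophilic conditions. The oxidation is placed after removal of the nitro group (a β-nitro silane eliminates with fluoride) and after the formyl group is gone (an enal is attacked by basic peroxide).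

**C6 methyl and C2 methylene (20 ⇒ 18 ⇒ 17 ⇒ 16).** The cascade necessarily leaves a formyl group on C6 and a nitro group on C2. The order is 1,2-reduction of the enal, then radical denitration, then deoxygenation of the primary allylic alcohol. Tin hydride would otherwise reduce the enal, and the hydride displacement would otherwise meet an acidic nitroalkane.

**Key disconnection (16 ⇒ 10 + 13).** Three bonds are cut: C3–C4, C1–C2 and C5=C6. Each pairs a donor and an acceptor that one secondary-amine catalyst can generate in turn: enamine C4 with nitroalkene C3, nitronate C2 with iminium C1, enamine C6 with aldehyde C5. Cutting here, and not at a single ring B bond, removes both rings and three ring stereocentres at once and leaves an open chain 10 whose only stereocentre is C11. The C3–C4 bond, which joins two neopentyl carbons, becomes a ring closure because C7–C11 already tethers the aldehyde to the nitroalkene. The forward reaction has to close a seven-membered ring by enamine Michael addition, then add the nitronate to 13 and finish with an aldol condensation, all with the ring-fusion and C1 configurations of 26.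

**Precursor 10 (10 ⇒ 9 ⇒ 5 + 6; 5 ⇒ 4 ⇒ 2 ⇒ 1).** The nitro group is placed on the vinyl group of 9 last, because a nitroalkene would not survive the organometallic step. Cutting C7–C8 gives bromide 5 and enal 6; the forward conjugate addition creates the quaternary C7 and the aldehyde at C5 in one step. Bromide 5 comes from 1 by silylation and selective cleavage of the trisubstituted alkene, so C11 with its methyl, oxygen and vinyl group is purchased in the correct configuration.

**Partners 13 and 24 (13 ⇒ 12 ⇒ 11; 24 ⇒ 22).** The silylacrolein 13 comes from 11 by hydrosilylation and allylic oxidation. Acid 24 comes from 22 by silylation.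

## Alternatives that were turned down

**Alternative 1: oxyallyl (4+3) cycloaddition.**
- *Disconnection:* ring B is opened at C9–C10 and C4–C7. This leaves a three-carbon oxyallyl unit (C7–C8–C9, oxygen on C8) and a diene C10=C11–C3=C4 made of the ring A alkene and an exocyclic aminovinyl group.
- *Forward key step:* a silver salt ionises the tertiary bromide A2 to a 2-silyloxyallyl cation, which combines with the chiral 2-aminodiene A3 (a single enantiomer, chosen for the required face); hydrolysis of the enamine gives the trans-fused diketone A1.
- *For:* it is convergent and makes ring B and the quaternary C7 in one step. A cation–alkene bond formation at C4–C7 is less sensitive to crowding than an enamine Michael addition, so on the formation of the hindered ring B bond this route is probably the stronger one.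
- *Against:* A1 carries a C8 carbonyl that the target lacks, and it must be removed beside the C11 ketone. The C11 carbinol then has to come from a methyl addition whose facial selectivity on the seven-membered ring is open. Ring A arrives bare, so the C6 methyl, the C5=C6 alkene and the C1 stereocentre all follow after the cycloaddition. The unsymmetrical cation must bond through its more substituted terminus to the ring carbon.
- *Comparison:* from A1 roughly nine operations remain (methyl addition, two-step C8 deoxygenation, ketal removal, α-methylation, dehydrogenation, reduction, esterification, deprotection), against six after the chosen key step. In place of the more robust bond formation, the chosen strategy offers C11 from the chiral pool and C1, C3 and C4 set in the ring-forming step.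

**Alternative 2: Robinson annulation of ring A onto a ring B ketone.**
- *Disconnection:* ring A is opened at C4–C5 and C2=C3. This leaves the protected ketol A5 (C3 carbonyl, C11 ether), reachable from the dienone A7, and the enone A6.
- *Forward key step:* the C4 enolate of A5, the only one possible because C11 is fully substituted, adds to the methylene of A6, and the methyl ketone carbon C2 condenses with C3 to give enone A4.
- *For:* the seven-membered ring with its gem-dimethyl group is bought, the enolate is regiodefined, every reaction type is classical, and A4 already has the C6 methyl and the C1 oxygen. On precedent for the individual reaction types this route is stronger than the chosen one.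
- *Against:* C11 must be created by asymmetric oxygenation at a fully substituted enolate carbon, with no chiral-pool source. Both Robinson stages are hindered (neopentyl enolate carbon C4, carbonyl C3 beside the quaternary C11), and an α-substituted vinyl ketone polymerises readily. C4 is related to C11 only across the trigonal C3, so its configuration is weakly controlled. The alkene of A4 is at C2=C3 and must be reduced trans-selectively before C5=C6 is introduced and C1 reduced.
- *Comparison:* the step count after the key step is similar to that of the chosen route, but the enantioselective entry and the ring-fusion control are unsolved. The chosen strategy offers a purchased C11 and catalyst control of C4, C3 and C1.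

**Alternative 3: cationic closure of ring B on a bisabolane-type monocycle.**
- *Disconnection:* only C4–C7 is cut. The precursor A9 is ring A as an extended silyl dienol ether (C1 oxygen, C6 methyl) with the side chain on C3 ending in a tertiary chloride at C7.
- *Forward key step:* a silver salt abstracts chloride, the γ-carbon C4 of the dienol ether attacks the C7 cation, and the enone A8 is returned with C5=C6 in place.
- *For:* A8 has the complete skeleton and every ring A substituent at the right oxidation level, so only ketone reduction, esterification and desilylation remain. On economy after the key step this route is clearly stronger than the chosen one, which needs four corrective steps (reduction, denitration, deoxygenation, C–Si oxidation). γ-Attack is favoured because the α-carbon C6 is substituted.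
- *Against:* a tertiary cation that must close a seven-membered ring onto a hindered carbon can lose a proton or shift a hydride faster than it cyclises. Both C3 and C11, adjacent centres of which one is fully substituted, must be set beforehand in a separate stereocontrolled synthesis of A9. The ring-fusion configuration is under substrate control only.
- *Comparison:* the chosen strategy pays with redox corrections. In return it needs only one purchased stereocentre, forms the hindered bond by a closed-shell addition whose C4 centre can equilibrate, and sets C1, C3 and C4 with a catalyst.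

Key step: step 8

## Route

Step 1
Reactants: 1 (R)-linalool
Product: 2 (3R)-3,7-dimethyl-3-(triethylsilyloxy)octa-1,6-diene
Conditions: TESOTf, 2,6-lutidine, CH2Cl2, −78 → 0 °C
Reagents that add atoms: triethylsilyl trifluoromethanesulfonate, CC[Si](CC)(CC)OS(=O)(=O)C(F)(F)F
Why: Silyl ether protection; a silyl triflate with a hindered pyridine base silylates tertiary alcohols that resist silyl chlorides. The ether prevents the hydroxyl from cyclising onto C8 electrophiles and survives the organometallic step.

Step 2
Reactants: 2 (3R)-3,7-dimethyl-3-(triethylsilyloxy)octa-1,6-diene
Product: 4 (4R)-4-methyl-4-(triethylsilyloxy)hex-5-en-1-ol, via C8 aldehyde 3 (not isolated)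
Conditions: O3 (1 equiv, Sudan Red 7B end point), pyridine, CH2Cl2, −78 °C; then NaBH4, MeOH, −78 → 0 °C
Reagents that add atoms: ozone, [O-][O+]=O
Why: Ozonolysis with borohydride work-up; ozone attacks the electron-rich trisubstituted alkene much faster than the vinyl group, which is deactivated by the allylic oxygen and shielded by the fully substituted carbon, and the dye end point stops the addition after one equivalent. Pyridine gives the carbonyl compounds directly, so 3 is reduced in the same flask.

Step 3
Reactants: 4 (4R)-4-methyl-4-(triethylsilyloxy)hex-5-en-1-ol
Product: 5 (3R)-6-bromo-3-methyl-3-(triethylsilyloxy)hex-1-ene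
Conditions: CBr4, PPh3, 2,6-lutidine, CH2Cl2, 0 °C
Reagents that add atoms: carbon tetrabromide, BrC(Br)(Br)Br
Why: Appel bromination of a primary alcohol under buffered, neutral conditions; the tertiary silyl ether and the vinyl group are untouched.

Step 4
Reactants: 5 (3R)-6-bromo-3-methyl-3-(triethylsilyloxy)hex-1-ene; 6 3-methylbut-2-enal
Product: 9 (7R)-3,3,7-trimethyl-7-(triethylsilyloxy)non-8-enal, via Grignard reagent 7 (not isolated), via trimethylsilyl enol ether 8 (not isolated)
Conditions: Mg, THF, rt; then CuBr·SMe2 (10 mol %), TMSCl, HMPA, 6, THF, −78 °C; then AcOH/THF/H2O, 0 °C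
Reagents that add atoms: none
Why: Copper-catalysed conjugate addition of a Grignard reagent accelerated by chlorotrimethylsilane, which traps the adduct as silyl enol ether 8 and so favours 1,4- over 1,2-addition even for a β,β-disubstituted enal; mild acid then frees the aldehyde. The step forms the C7–C8 bond, the quaternary C7 and the C5 aldehyde with its α-methylene C4.

Step 5
Reactants: 9 (7R)-3,3,7-trimethyl-7-(triethylsilyloxy)non-8-enal
Product: 10 (7R,8E)-3,3,7-trimethyl-9-nitro-7-(triethylsilyloxy)non-8-enal
Conditions: AgNO2, TEMPO (0.4 equiv), 4 Å MS, ClCH2CH2Cl, 70 °C
Reagents that add atoms: silver nitrite, [Ag+].[O-]N=O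
Why: Radical nitration of a terminal alkene: NO2 radical adds to the CH2 terminus, TEMPO traps the carbon radical and then removes hydrogen, which gives the E nitroalkene. The allylic carbon C11 has no hydrogen, so no allylic nitro isomer can form.

Step 6
Reactants: 11 prop-2-yn-1-ol
Product: 12 (E)-3-(1,1,3,3,3-pentamethyldisiloxanyl)prop-2-en-1-ol
Conditions: Me3SiOSiMe2H, PtCl2 (1 mol %), XPhos (2 mol %), THF, 50 °C
Reagents that add atoms: pentamethyldisiloxane, C[Si](C)(C)O[SiH](C)C
Why: Platinum-catalysed syn hydrosilylation of a terminal alkyne; with the bulky phosphine, silicon goes to the terminal carbon and the E vinylsilane results. The siloxy substituent on silicon is chosen so that the later C–Si oxidation needs no electrophile.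

Step 7
Reactants: 12 (E)-3-(1,1,3,3,3-pentamethyldisiloxanyl)prop-2-en-1-ol
Product: 13 (E)-3-(1,1,3,3,3-pentamethyldisiloxanyl)prop-2-enal
Conditions: MnO2, CH2Cl2, rt
Reagents that add atoms: none
Why: MnO2 oxidises allylic alcohols selectively to enals without E/Z isomerisation and without touching the vinylsilane or the siloxane.

Step 8
Reactants: 10 (7R,8E)-3,3,7-trimethyl-9-nitro-7-(triethylsilyloxy)non-8-enal; 13 (E)-3-(1,1,3,3,3-pentamethyldisiloxanyl)prop-2-enal
Product: 16 trans-fused bicyclic enal (C1 pentamethyldisiloxanyl; C2 nitro; C6 formyl; C5=C6; C11 triethylsilyl ether; C1 C3 C4 C11 configured as in 26), via ring B nitro aldehyde 14 (not isolated), via ring B dialdehyde 15 (not isolated)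
Conditions: (R)-α,α-diphenylprolinol trimethylsilyl ether (20 mol %), PhCO2H (20 mol %), toluene (0.05 M), rt; then 13 (1.5 equiv), 0 °C → rt
Reagents that add atoms: none
Why: Proposed new method: a seven-membered enamine-to-nitroalkene Michael closure between two carbons that each adjoin a fully substituted centre has not been shown, and the closest known reaction types are the amine-catalysed aldehyde/nitroalkene/enal Michael–Michael–aldol three-component cascade and the intramolecular enamine Michael cyclisations that give five- and six-membered rings. The catalyst condenses with 10 to an E enamine whose C4 adds to C3 of the tethered nitroalkene (ring B, 7-(enolexo)-exo-trig) to give 14, so the tether turns the encounter of two hindered carbons into a cyclisation. The nitronate of 14 then adds through C2 to C1 of the iminium ion of 13 to give 15, whose enamine carbon C6 attacks the C5 aldehyde (ring A, 6-(enolexo)-exo-trig aldol), and dehydration releases 16 and the catalyst. C4 is set by attack on the enamine face remote from the diphenyl(silyloxy)methyl group and stays epimerisable, so it can settle trans to C3; C3 follows from the topicity of the Michael step, for which the R catalyst is chosen because the S catalyst gives the mirror-image pattern in the intermolecular cascade, and this topicity must be matched with the C11 centre. C1 is set by the catalyst, which shields one face of the iminium ion, and C2 equilibrates through the nitronate and is removed later. The chemoselectivity needed is enamine to nitroalkene before enamine to enal, then nitronate to iminium ion; it is secured by the higher electrophilicity of the nitroalkene, by the intramolecular first step, by adding 13 only after 10 is consumed, and by the absence of γ-hydrogens in the nitroalkene (C11 is fully substituted), which excludes its isomerisation.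

Step 9
Reactants: 16 trans-fused bicyclic enal
Product: 17 nitro allylic alcohol (C6 hydroxymethyl; otherwise as 16)
Conditions: NaBH4, CeCl3·7H2O, MeOH, −78 → −20 °C
Reagents that add atoms: none
Why: Luche reduction: NaBH4 with CeCl3 reduces the enal in the 1,2-sense only, and the nitro group, the allylsilane and both Si–O bonds are inert at low temperature. The reduction precedes the tin hydride step because stannyl radicals would reduce the enal.

Step 10
Reactants: 17 nitro allylic alcohol
Product: 18 allylic alcohol (C2 methylene; C1 pentamethyldisiloxanyl; C6 hydroxymethyl; C11 triethylsilyl ether)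
Conditions: Bu3SnH (5 equiv), AIBN, toluene, 110 °C
Reagents that add atoms: none
Why: Radical denitration: the stannyl radical adds to a nitro oxygen and the adduct fragments to the secondary C2 radical, which abstracts hydrogen from the hydride; unactivated secondary nitroalkanes need refluxing toluene and excess hydride. A high hydride concentration also suppresses rearrangement of the homoallylic radical, and a β-silyl group is not lost from a carbon radical.

Step 11
Reactants: 18 allylic alcohol
Product: 20 C6-methyl allylsilane (C1 pentamethyldisiloxanyl; C5=C6 with methyl on C6; C11 triethylsilyl ether), via allylic mesylate 19 (not isolated)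
Conditions: MsCl, Et3N, THF, −20 °C; then LiBHEt3, THF, −20 → 0 °C
Reagents that add atoms: none
Why: Sulfonate formation and SN2 displacement by hydride at the primary allylic carbon convert CH2OH into CH3 without moving the C5=C6 bond, because attack at the hindered ring carbon C5 (SN2') is much slower. The step follows the denitration so that the hydride does not meet an acidic nitroalkane.

Step 12
Reactants: 20 C6-methyl allylsilane
Product: 21 C1 alcohol (C1 hydroxyl configured as in 26; C11 triethylsilyl ether)
Conditions: H2O2 (30 % aq), KF, KHCO3, THF/MeOH (1:1), rt → 40 °C
Reagents that add atoms: hydrogen peroxide, OO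
Why: Tamao oxidation: fluoride and hydroperoxide act at silicon and C1 migrates from silicon to oxygen with retention, so C1 keeps the configuration set in step 8. Because silicon already carries oxygen, no electrophilic dearylation is needed and the allylsilane never meets an electrophile that would cause protodesilylation with allylic shift; the unactivated alkene is inert to basic H2O2.

Step 13
Reactants: 22 isovanillic acid
Product: 24 3-(tert-butyldimethylsilyloxy)-4-methoxybenzoic acid, via bis-silylated acid 23 (not isolated)
Conditions: TBSCl (2.5 equiv), imidazole, DMF, rt; then AcOH/THF/H2O, rt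
Reagents that add atoms: tert-butyldimethylsilyl chloride, CC(C)(C)[Si](C)(C)Cl
Why: Silylation of phenol and carboxylic acid, then selective hydrolysis of the far more labile silyl ester in aqueous acetic acid, which leaves the aryl silyl ether.

Step 14
Reactants: 21 C1 alcohol; 24 3-(tert-butyldimethylsilyloxy)-4-methoxybenzoic acid
Product: 25 protected ester (C1 3-(tert-butyldimethylsilyloxy)-4-methoxybenzoate; C11 triethylsilyl ether)
Conditions: DCC, DMAP (0.2 equiv), CH2Cl2, 0 °C → rt
Reagents that add atoms: none
Why: Steglich esterification of a secondary allylic alcohol under neutral conditions; the C1–O bond is not broken, so the C1 configuration is retained, and the tertiary hydroxyl and the phenol are masked.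

Step 15
Reactants: 25 protected ester
Product: 26 CNP0210711.2, the C1 isovanillate of the (1R,3R,4R,11R) bicyclic diol
Conditions: TBAF, AcOH (1:1), THF, 0 °C → rt
Reagents that add atoms: none
Why: Fluoride-mediated desilylation of the aryl and the tertiary alkyl silyl ether; acetic acid buffers phenoxide and alkoxide, so the allylic ester neither migrates nor hydrolyses.

## Compound list

1 | (R)-linalool, (3R)-3,7-dimethylocta-1,6-dien-3-ol | C=C[C@](C)(O)CCC=C(C)C | starting material
2 | (3R)-3,7-dimethyl-3-(triethylsilyloxy)octa-1,6-diene | C=C[C@](C)(O[Si](CC)(CC)CC)CCC=C(C)C | intermediate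
3 | (4R)-4-methyl-4-(triethylsilyloxy)hex-5-enal | C=C[C@](C)(O[Si](CC)(CC)CC)CCC=O | intermediate
4 | (4R)-4-methyl-4-(triethylsilyloxy)hex-5-en-1-ol | C=C[C@](C)(O[Si](CC)(CC)CC)CCCO | intermediate
5 | (3R)-6-bromo-3-methyl-3-(triethylsilyloxy)hex-1-ene | C=C[C@](C)(O[Si](CC)(CC)CC)CCCBr | intermediate
6 | 3-methylbut-2-enal | CC(C)=CC=O | starting material
7 | [(4R)-4-methyl-4-(triethylsilyloxy)hex-5-en-1-yl]magnesium bromide | C=C[C@](C)(O[Si](CC)(CC)CC)CCC[Mg]Br | intermediate
8 | (1E,7R)-3,3,7-trimethyl-7-(triethylsilyloxy)-1-(trimethylsilyloxy)nona-1,8-diene | C=C[C@](C)(O[Si](CC)(CC)CC)CCCC(C)(C)/C=C/O[Si](C)(C)C | intermediate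
9 | (7R)-3,3,7-trimethyl-7-(triethylsilyloxy)non-8-enal | C=C[C@](C)(O[Si](CC)(CC)CC)CCCC(C)(C)CC=O | intermediate
10 | (7R,8E)-3,3,7-trimethyl-9-nitro-7-(triethylsilyloxy)non-8-enal | O=CCC(C)(C)CCC[C@@](C)(O[Si](CC)(CC)CC)/C=C/[N+](=O)[O-] | intermediate
11 | prop-2-yn-1-ol (propargyl alcohol) | C#CCO | starting material
12 | (E)-3-(1,1,3,3,3-pentamethyldisiloxanyl)prop-2-en-1-ol | OC/C=C/[Si](C)(C)O[Si](C)(C)C | intermediate
13 | (E)-3-(1,1,3,3,3-pentamethyldisiloxanyl)prop-2-enal | O=C/C=C/[Si](C)(C)O[Si](C)(C)C | intermediate
14 | ring B nitro aldehyde: cycloheptane with formyl on C4 trans to nitromethyl on C3, two methyls on C7, methyl and triethylsilyloxy on C11 | O=C[C@@H]1[C@@H](C[N+](=O)[O-])[C@](C)(O[Si](CC)(CC)CC)CCCC1(C)C | intermediate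
15 | ring B dialdehyde: as 14, with C2 (nitro) bonded to C1, which carries the pentamethyldisiloxanyl group and the 2-oxoethyl arm (C6 and its formyl carbon) | O=C[C@@H]1[C@@H]([C@H]([N+](=O)[O-])[C@H](CC=O)[Si](C)(C)O[Si](C)(C)C)[C@](C)(O[Si](CC)(CC)CC)CCCC1(C)C | intermediate
16 | trans-fused bicyclic enal: C1 pentamethyldisiloxanyl (on the face of H-3), C2 nitro (trans to silicon), C6 formyl, C5=C6, C7 dimethyl, C11 methyl and triethylsilyloxy | C[Si](C)(C)O[Si](C)(C)[C@@H]1[C@@H]([N+](=O)[O-])[C@@H]2[C@@H](C=C1C=O)C(C)(C)CCC[C@@]2(C)O[Si](CC)(CC)CC | intermediate
17 | nitro allylic alcohol: as 16 with C6 hydroxymethyl | C[Si](C)(C)O[Si](C)(C)[C@@H]1[C@@H]([N+](=O)[O-])[C@@H]2[C@@H](C=C1CO)C(C)(C)CCC[C@@]2(C)O[Si](CC)(CC)CC | intermediate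
18 | allylic alcohol: as 17 with C2 methylene | C[Si](C)(C)O[Si](C)(C)[C@@H]1C[C@@H]2[C@@H](C=C1CO)C(C)(C)CCC[C@@]2(C)O[Si](CC)(CC)CC | intermediate
19 | allylic mesylate of 18 | C[Si](C)(C)O[Si](C)(C)[C@@H]1C[C@@H]2[C@@H](C=C1COS(C)(=O)=O)C(C)(C)CCC[C@@]2(C)O[Si](CC)(CC)CC | intermediate
20 | C6-methyl allylsilane: C1 pentamethyldisiloxanyl, C5=C6 with methyl on C6, C11 triethylsilyl ether | C[Si](C)(C)O[Si](C)(C)[C@@H]1C[C@@H]2[C@@H](C=C1C)C(C)(C)CCC[C@@]2(C)O[Si](CC)(CC)CC | intermediate
21 | C1 alcohol: (1R,3R,4R,11R) bicyclic diol as its C11 triethylsilyl ether | O[C@@H]1C[C@@H]2[C@@H](C=C1C)C(C)(C)CCC[C@@]2(C)O[Si](CC)(CC)CC | intermediate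
22 | isovanillic acid, 3-hydroxy-4-methoxybenzoic acid | COc1ccc(C(=O)O)cc1O | starting material
23 | tert-butyldimethylsilyl 3-(tert-butyldimethylsilyloxy)-4-methoxybenzoate | COc1ccc(C(=O)O[Si](C)(C)C(C)(C)C)cc1O[Si](C)(C)C(C)(C)C | intermediate
24 | 3-(tert-butyldimethylsilyloxy)-4-methoxybenzoic acid | COc1ccc(C(=O)O)cc1O[Si](C)(C)C(C)(C)C | intermediate
25 | protected ester: C1 3-(tert-butyldimethylsilyloxy)-4-methoxybenzoate of 21 | COc1ccc(C(=O)O[C@@H]2C[C@@H]3[C@@H](C=C2C)C(C)(C)CCC[C@@]3(C)O[Si](CC)(CC)CC)cc1O[Si](C)(C)C(C)(C)C | intermediate
26 | CNP0210711.2: (1R,3R,4R,11R) trans-fused bicyclic diol (C5=C6, methyl on C6, two methyls on C7, methyl and hydroxyl on C11) esterified at C1 with 3-hydroxy-4-methoxybenzoic acid | COc1ccc(C(=O)O[C@@H]2C[C@@H]3[C@@H](C=C2C)C(C)(C)CCC[C@@]3(C)O)cc1O | target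

## Step count and least certain steps

Total: 15 steps. Longest linear sequence: 12 steps (steps 1–5, 8–12, 14 and 15); steps 6–7 and step 13 are side branches.

**Step 8 (key step, marked as a proposed new method).**
What may go wrong:
- The seven-membered closure may be slower than intermolecular enamine–nitroalkene addition, which leads to oligomerisation.
- The facial selectivity at C3 may be poor if the C11 centre and the catalyst are mismatched.
- The hindered nitronate may add sluggishly to the iminium ion.

Inside the strategy, the handles are dilution in the first stage, late addition of 13, and the size of the C11 oxygen substituent (free hydroxyl or trimethylsilyl instead of triethylsilyl).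

Fallback with known reactions only, setting out from 9 and returning at 21: the ring system is built by an intramolecular Diels–Alder reaction with the nitroalkene as dienophile. Wittig olefination of 9 with 2-(triphenylphosphoranylidene)propanal (toluene, 100 °C) should give the E enal (2E,9R)-2,5,5,9-tetramethyl-9-(triethylsilyloxy)undeca-2,10-dienal F1. Nitration of its vinyl group as in step 5 should give the nitroalkene enal F2. TMSOTf and Et3N (Et2O, −78 → 0 °C) remove a C4 hydrogen and silylate oxygen to give the (1E,3E) silyl dienol ether F3, whose diene is C1=C6–C5=C4 with the silyloxy group on C1. Heating in toluene forms C3–C4 and C1–C2 in one cycloaddition and should give the nitro cycloadduct F4 (C1 trimethylsilyl ether, C2 nitro, methyl on C6, C5=C6). The E,E diene places the C1 oxygen cis to the C4–C7 bond, and a nitro-endo transition state with the tether exo gives the trans ring fusion. Bu3SnH/AIBN then removes the nitro group while C1 is still protected (a free β-nitro alcohol could undergo retro-nitroaldol cleavage), giving the silyl ether F5, and K2CO3 in MeOH cleaves the trimethylsilyl ether to 21. This fallback gives up catalyst control: the face used relative to C11 depends on the substrate alone.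

**Step 5.**
What may go wrong: NO2 or TEMPO may abstract hydrogen from the aldehyde, or the addition to the hindered vinyl group may be slow.

Fallback, from 9 back to 10, by nitroaldol chemistry: the aldehyde is masked with HC(OMe)3 and PPTS in MeOH as the dimethyl acetal F6. Ozonolysis of the vinyl group (O3, CH2Cl2, −78 °C; PPh3) gives the α-silyloxy aldehyde F7. Henry addition of nitromethane (Et3N) gives the nitro alcohol F8. MsCl/Et3N dehydrates it to the E nitroalkene acetal F9, and aqueous oxalic acid in THF frees the aldehyde 10. Here C2 comes from nitromethane and the old vinyl terminus is lost.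

**Step 10.**
What may go wrong: the stannyl nitroxide of an unactivated secondary nitro group fragments slowly, so conversion may be incomplete, and the C2 radical may rearrange through a cyclopropylcarbinyl radical before it is reduced.

Fallback, from 17 back to 18, without a carbon radical chain: reduction of the nitro group with NiCl2·6H2O and NaBH4 in MeOH gives the primary amine F10. Hydroxylamine-O-sulfonic acid in cold aqueous NaOH/EtOH replaces the amino group by hydrogen through the diazene, with loss of nitrogen, to give 18.

**Step 12.**
What may go wrong: fluoride may cleave the allyl–silicon bond (protodesilylation, with or without allylic shift) in competition with the migration to oxygen, and the tertiary silyl ether may be partly lost.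

Fallback, from 18 back to 21: the oxidation is moved ahead of the deoxygenation and activated internally. A catalytic amount of t-BuOK in THF lets the C6 hydroxymethyl oxygen displace trimethylsilanolate from silicon to give the cyclic alkoxysilane F11, a five-membered oxasilolane fused to ring A. F11 is oxidised without fluoride (H2O2, KHCO3, MeOH/THF) to the diol F12. 2,4,6-Triisopropylbenzenesulfonyl chloride (Et3N, DMAP, CH2Cl2, 0 °C) sulfonylates only the primary hydroxyl to give the monosulfonate F13, and LiBHEt3 displaces the sulfonate to give 21.

## Further compounds

F1 | step 8 | (2E,9R)-2,5,5,9-tetramethyl-9-(triethylsilyloxy)undeca-2,10-dienal | C=C[C@](C)(O[Si](CC)(CC)CC)CCCC(C)(C)C/C=C(\C)C=O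
F2 | step 8 | (2E,9R,10E)-2,5,5,9-tetramethyl-11-nitro-9-(triethylsilyloxy)undeca-2,10-dienal | O=C/C(C)=C/CC(C)(C)CCC[C@@](C)(O[Si](CC)(CC)CC)/C=C/[N+](=O)[O-]
F3 | step 8 | (1E,3E) trimethylsilyl dienol ether of F2 (diene C1=C6–C5=C4, silyloxy on C1) | C[Si](C)(C)O/C=C(C)/C=C/C(C)(C)CCC[C@@](C)(O[Si](CC)(CC)CC)/C=C/[N+](=O)[O-]
F4 | step 8 | nitro cycloadduct: trans-fused bicycle with C1 trimethylsilyloxy, C2 nitro (cis to the C1 oxygen), methyl on C6, C5=C6, C11 triethylsilyl ether | C[Si](C)(C)O[C@@H]1[C@H]([N+](=O)[O-])[C@@H]2[C@@H](C=C1C)C(C)(C)CCC[C@@]2(C)O[Si](CC)(CC)CC
F5 | step 8 | C1 trimethylsilyl ether of 21 | C[Si](C)(C)O[C@@H]1C[C@@H]2[C@@H](C=C1C)C(C)(C)CCC[C@@]2(C)O[Si](CC)(CC)CC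
F6 | step 5 | (3R)-9,9-dimethoxy-3,7,7-trimethyl-3-(triethylsilyloxy)non-1-ene (dimethyl acetal of 9) | COC(CC(C)(C)CCC[C@@](C)(O[Si](CC)(CC)CC)C=C)OC
F7 | step 5 | (2R)-8,8-dimethoxy-2,6,6-trimethyl-2-(triethylsilyloxy)octanal | COC(CC(C)(C)CCC[C@@](C)(O[Si](CC)(CC)CC)C=O)OC
F8 | step 5 | nitro alcohol from F7 and nitromethane (both carbinol epimers) | COC(CC(C)(C)CCC[C@@](C)(O[Si](CC)(CC)CC)C(O)C[N+](=O)[O-])OC
F9 | step 5 | dimethyl acetal of 10 | COC(CC(C)(C)CCC[C@@](C)(O[Si](CC)(CC)CC)/C=C/[N+](=O)[O-])OC
F10 | step 10 | C2 primary amine corresponding to 17 | C[Si](C)(C)O[Si](C)(C)[C@@H]1[C@@H](N)[C@@H]2[C@@H](C=C1CO)C(C)(C)CCC[C@@]2(C)O[Si](CC)(CC)CC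
F11 | step 12 | cyclic alkoxysilane: dimethylsilylene bridging C1 and the oxygen of the C6 hydroxymethyl group | C[Si]3(C)[C@@H]1C[C@@H]2[C@@H](C=C1CO3)C(C)(C)CCC[C@@]2(C)O[Si](CC)(CC)CC
F12 | step 12 | diol: C1 hydroxyl and C6 hydroxymethyl, C11 triethylsilyl ether | O[C@@H]1C[C@@H]2[C@@H](C=C1CO)C(C)(C)CCC[C@@]2(C)O[Si](CC)(CC)CC
F13 | step 12 | primary 2,4,6-triisopropylbenzenesulfonate of F12 | O[C@@H]1C[C@@H]2[C@@H](C=C1COS(=O)(=O)c3c(C(C)C)cc(C(C)C)cc3C(C)C)C(C)(C)CCC[C@@]2(C)O[Si](CC)(CC)CC
A1 | alternative 1 | trans-fused C8,C11-diketone with C1 ethylene ketal | C13(OCCO3)C[C@@H]2[C@@H](CC1)C(C)(C)C(=O)CCC2=O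
A2 | alternative 1 | 3-bromo-3-methyl-2-(triethylsilyloxy)but-1-ene | C=C(O[Si](CC)(CC)CC)C(C)(C)Br
A3 | alternative 1 | 7-[1-(2-(methoxymethyl)pyrrolidin-1-yl)vinyl]-1,4-dioxaspiro[4.5]dec-7-ene (representative chiral aminodiene; the structure does not show the hand of its pyrrolidine) | C=C(N1CCCC1COC)C1=CCCC2(C1)OCCO2
A4 | alternative 2 | bicyclic C1 enone (C2=C3) with methyl on C6 and C11 methoxymethyl ether | O=C1C=C2[C@@H](C[C@@H]1C)C(C)(C)CCC[C@@]2(C)OCOC
A5 | alternative 2 | (2R)-2-(methoxymethoxy)-2,6,6-trimethylcycloheptan-1-one | COCO[C@]1(C)CCCC(C)(C)CC1=O
A6 | alternative 2 | 3-methylbut-3-en-2-one | CC(=O)C(C)=C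
A7 | alternative 2 | eucarvone, 2,6,6-trimethylcyclohepta-2,4-dien-1-one | CC1=CC=CC(C)(C)CC1=O
A8 | alternative 3 | bicyclic C1 enone with C5=C6, methyl on C6 and C11 tert-butyldimethylsilyl ether | O=C1C[C@@H]2[C@@H](C=C1C)C(C)(C)CCC[C@@]2(C)O[Si](C)(C)C(C)(C)C
A9 | alternative 3 | ring A trimethylsilyl dienol ether (C1=C6–C5=C4) with the C3 side chain C11(methyl)(tert-butyldimethylsilyloxy)–(CH2)3–C7(CH3)2Cl | CC1=C(O[Si](C)(C)C)C[C@H](C=C1)[C@](C)(O[Si](C)(C)C(C)(C)C)CCCC(C)(C)Cl
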